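At late times theta stands still near 50.5% of the substrate charged, while eta is still climbing at 68.1%.

all flasks: free catalyst 24 mM

| charge | substrate | partner | added ligand | temperature | remark | time |
|---|---|---|---|---|---|---|
| eta | 1 M | 2 M | 21 mM | 30 °C | run made earlier |  |
| theta | 1 M | 2 M | 45 mM | 41 °C | run made earlier |  |
| dawn | 1.0 M | 2.00 M | 33 mM | 35 °C |  | 6.0 d |
| midnight | 1.0 M | 2.00 M | 15 mM | 35 °C |  | 25 d |

| run | time / d | target / % |
|---|---|---|
| eta | 0.417 | 11.6 |
| eta | 1.25 | 30.8 |
| eta | 2.00 | 42.4 |
| eta | 3.00 | 53.4 |
| eta | 5.00 | 65.8 |
| eta | 6.00 | 68.1 |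
| theta | 0.417 | 24.7 |
| theta | 1.25 | 43.8 |
| theta | 2.00 | 48.0 |
| theta | 3.00 | 51.0 |
| theta | 5.00 | 50.5 |
| theta | 6.00 | 50.5 |

(readings scatter by 0.5 percentage points)

- the winner by amount of target, in percent of the substrate charged; "neither" if no more than 2 percentage points parts them (dawn / midnight / neither)
- how much target is there at the end, in percent of the substrate charged: dawn
- how much target is there at the end, in percent of the substrate charged: midnight

- the numbers in the tables scatter by 0.5 percentage points (one standard deviation)

My own reckoning takes each run as one exponential climb to a level. It reads that level as the end of the partner, which goes two ways at rates proportional to it, so their ratio holds through a run. These readings can't prove this. Eta's readings at 3.00 d and 6.00 d are equally spaced from the start and give its level: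

level, eta = 73.7%

The split is partner turned into target per partner lost otherwise, a selectivity factor. It is read from each level, then interpolated in its logarithm, 0.455 of the way from eta to theta, with the ligand difference set aside:

split: eta 0.583, theta 0.338, at 35 °C 0.455

level at 35 °C = 62.5% of the substrate charged

The ladder of times then runs as follows, the ligand difference again set aside:

theta's half-time of climb: 0.430 d

eta's rate 0.430 d⁻¹, theta's 1.61 d⁻¹, at 35 °C 0.784 d⁻¹

half-time at 35 °C: 0.884 d

dawn's 6.0 d: 6.79 half-times, 0.906% of the climb left, target 62.0%

midnight's 25 d: 28.3 half-times, target on the level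

Midnight leads dawn by 0.50 percentage points, less than the margin, so this reckoning says neither.

The forecast also says neither, with dawn at 62.5% and midnight at 64%, but on another reading of the level: “equilibrium lies near 64% for both runs”.

The flask gives neither: dawn 61.6%, midnight 62.3%. Dawn ends with 0.72% of its partner and 36% of its substrate: the partner, charged at twice the substrate, is the limiting reagent.

    substrate + free catalyst → catalyst intermediate A (k = 0.310 M⁻¹ min⁻¹, Ea = 56.0 kJ mol⁻¹)
    catalyst intermediate A → catalyst intermediate B (k = 3.50 min⁻¹, Ea = 92.0 kJ mol⁻¹)
    partner + catalyst intermediate B → catalyst intermediate C (k = 0.00770 M⁻¹ min⁻¹, Ea = 72.0 kJ mol⁻¹)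
    catalyst intermediate C → free catalyst + target (k = 1.30 min⁻¹, Ea = 77.0 kJ mol⁻¹)
    partner → decomposed reagent (k = 3.90 × 10⁻⁴ min⁻¹, Ea = 111 kJ mol⁻¹)
    free catalyst + added ligand ⇌ idle complex (K = 9.80 M⁻¹, k = 0.130 M⁻¹ min⁻¹, Ea = 72.0 kJ mol⁻¹, ΔH = 25.0 kJ mol⁻¹)
    (constants at 35 °C)

The split 0.455 reckons 1.37 M of partner lost the other way, and midnight holds 1.38 M of decomposed reagent.

The split speaks of partner, so dawn's recipe with 2.5 M of substrate should reach the same level in moles of target, told over a larger charge: 25.0%. That flask gives 25.1%, with 74% of its substrate left.

The readings were generated by integration from invented constants.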